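The 14-membered carbocycle (cembrane numbering: C1 isopropenyl, C2 OAc, C4 CH2OAc, C7 OH) is opened at the C4(sp2)–C5(sp3) bond. One operation, chemoselective hydroboration followed by B-alkyl Suzuki–Miyaura macrocyclisation, turns the only monosubstituted alkene of an acyclic pentaene into the C5 nucleophile. It joins C5 to C4 with retention, which closes the ring and fixes the C3=C4 geometry. It exploits two features. C5–C6–C7(O) is the hydroboration retron of a vinyl carbinol. C5 lies cis to C2 across C3=C4, exactly where C2–OH-directed trans-hydroalumination of a propargylic alcohol places iodine. The precursor is an open-chain (Z)-vinyl iodide built from geranyl acetate, pent-1-en-4-yn-3-ol and a silyloxybutynal.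

Key step: step 11

Remark: the atom labels C1–C20 are the cembrane labels of the target and are used for all intermediates.
Assumption: (R)-TRIP is taken to direct the allyl transfer of step 8 to the Re face of the aldehyde, as it does with simple aldehydes; should the sense be opposite, (S)-TRIP would be used.

Step 1
Reactants: 1 geranyl acetate, (2E)-3,7-dimethylocta-2,6-dien-1-yl acetate
Product: 2 (2E,6E)-8-hydroxy-3,7-dimethylocta-2,6-dien-1-yl acetate
Conditions: SeO2 (10 mol%), t-BuOOH (2 equiv), salicylic acid (10 mol%), CH2Cl2, 0 °C to rt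
Reagents that add atoms: tert-butyl hydroperoxide, CC(C)(C)OO
Why: Riley allylic oxidation (ene reaction, then [2,3]-sigmatropic shift) attacks the electron-rich distal trisubstituted alkene, the acetate deactivating the proximal one, and should give the (E)-allylic alcohol at the future C16.

Step 2
Reactants: 3 racemic pent-1-en-4-yn-3-ol
Product: 5 racemic (Z)-2-methyl-1-(tributylstannyl)penta-1,4-dien-3-ol, via dimagnesium chelate 4 (not isolated)
Conditions: MeMgBr (2.3 equiv), CuI (10 mol%), THF, -20 °C to rt; then Bu3SnCl, 0 °C to rt; H2O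
Reagents that add atoms: methylmagnesium bromide, C[Mg]Br; tributyltin chloride, CCCC[Sn](Cl)(CCCC)CCCC
Why: Copper-catalysed anti-carbomagnesiation of the propargylic alkoxide puts methyl on the internal alkyne carbon (C8) and magnesium on the terminal carbon (C9) cis to the carbinol in a five-membered chelate, so stannylation with retention should give the (Z)-stannane that defines the C8=C9 geometry.

Step 3
Reactants: 2 (2E,6E)-8-hydroxy-3,7-dimethylocta-2,6-dien-1-yl acetate; 5 racemic (Z)-2-methyl-1-(tributylstannyl)penta-1,4-dien-3-ol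
Product: 6 racemic (2E,6E,9Z)-2,6,10-trimethyltrideca-2,6,9,12-tetraene-1,11-diol
Conditions: Pd(dba)2 (5 mol%), LiCl (3 equiv), DMF, rt to 40 °C
Reagents that add atoms: none
Why: Stille coupling of an allylic acetate with an alkenylstannane: zerovalent palladium ionises only the acetate, and the π-allylpalladium chloride couples at its unsubstituted terminus (C10) with C9, keeping both alkene geometries and tolerating the two free hydroxyl groups.

Step 4
Reactants: 6 racemic (2E,6E,9Z)-2,6,10-trimethyltrideca-2,6,9,12-tetraene-1,11-diol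
Product: 7 (2E,6E,9Z,11S)-11-hydroxy-2,6,10-trimethyltrideca-2,6,9,12-tetraen-1-yl acetate
Conditions: immobilised Candida antarctica lipase B, vinyl acetate, MTBE, 30 °C, stopped just past half conversion of the secondary carbinol
Reagents that add atoms: vinyl acetate, C=COC(C)=O
Why: Lipase-catalysed transesterification used as a kinetic resolution: the enzyme acetylates the primary C16 hydroxyl of both enantiomers and, by the empirical size rule for secondary alcohols (vinyl medium, 1-methylalkenyl large), only the (R)-carbinol, so the (S)-C7 alcohol stays free and C7 is set.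

Step 5
Reactants: 7 (2E,6E,9Z,11S)-11-hydroxy-2,6,10-trimethyltrideca-2,6,9,12-tetraen-1-yl acetate
Product: 8 (2E,6E,9Z,11S)-11-[(tert-butyldimethylsilyl)oxy]-2,6,10-trimethyltrideca-2,6,9,12-tetraen-1-yl acetate
Conditions: TBSCl, imidazole, DMAP (cat.), DMF, rt
Reagents that add atoms: tert-butyldimethylsilyl chloride, CC(C)(C)[Si](C)(C)Cl
Why: Standard imidazole-promoted silylation masks the doubly allylic C7 hydroxyl for the hydride, borane and palladium steps ahead without touching the stereocentre or the primary acetate.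

Step 6
Reactants: 8 (2E,6E,9Z,11S)-11-[(tert-butyldimethylsilyl)oxy]-2,6,10-trimethyltrideca-2,6,9,12-tetraen-1-yl acetate
Product: 9 2-{(2E,6E,9Z,11S)-11-[(tert-butyldimethylsilyl)oxy]-2,6,10-trimethyltrideca-2,6,9,12-tetraen-1-yl}-4,4,5,5-tetramethyl-1,3,2-dioxaborolane
Conditions: B2pin2 (1.1 equiv), Pd2(dba)3 (2.5 mol%), DMSO, 50 °C
Reagents that add atoms: bis(pinacolato)diboron, CC1(C)OB(OC1(C)C)B1OC(C)(C)C(C)(C)O1
Why: Miyaura-type allylic borylation: zerovalent palladium ionises the primary allylic acetate, the acetate-bound π-allylpalladium transmetallates with B2pin2, and C–B reductive elimination at the unsubstituted terminus should keep the (E)-geometry, while the allylic silyl ether is not ionised.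

Step 7
Reactants: 10 tert-butyldimethyl(prop-2-yn-1-yloxy)silane
Product: 13 4-[(tert-butyldimethylsilyl)oxy]but-2-ynal, via lithium acetylide 11 (not isolated), via lithium hemiaminolate 12 (not isolated)
Conditions: n-BuLi, THF, -78 °C; DMF, -78 to 0 °C; inverse quench into cold aqueous buffer (pH 6)
Reagents that add atoms: N,N-dimethylformamide, CN(C)C=O
Why: Formylation of a lithium acetylide with DMF, the buffered inverse quench releasing the ynal from the hemiaminolate without conjugate addition of the liberated amine.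

Step 8
Reactants: 9 the (E)-allylboronate of step 6; 13 4-[(tert-butyldimethylsilyl)oxy]but-2-ynal
Product: 15 (4R,5R,8E,11Z,13S)-1,13-bis[(tert-butyldimethylsilyl)oxy]-8,12-dimethyl-5-(prop-1-en-2-yl)pentadeca-8,11,14-trien-2-yn-4-ol, via pinacol borate 14 (not isolated)
Conditions: (R)-TRIP [(R)-3,3'-bis(2,4,6-triisopropylphenyl)-1,1'-binaphthyl-2,2'-diyl hydrogen phosphate, 5 mol%], 4 Å MS, toluene, -30 °C; aqueous work-up
Reagents that add atoms: none
Why: Chiral phosphoric acid-catalysed allylboration through a closed chair (Zimmerman–Traxler) transition state: the (E)-γ-substituted boronate gives the anti C1/C2 relationship, and the catalyst, hydrogen-bonded to a boronate oxygen and the formyl hydrogen, directs attack to the Re face of 13, which sets C1 (R) and C2 (R here, S in the ring only through a change of CIP ranking) and unveils the isopropenyl group by allyl transposition.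

Step 9
Reactants: 15 the anti homoallylic propargylic alcohol of step 8
Product: 17 (2Z,4R,5R,8E,11Z,13S)-1,13-bis[(tert-butyldimethylsilyl)oxy]-2-iodo-8,12-dimethyl-5-(prop-1-en-2-yl)pentadeca-2,8,11,14-tetraen-4-ol, via cyclic alkenylalanate 16 (not isolated)
Conditions: NaAlH2(OCH2CH2OCH3)2 (1.6 equiv), THF, 0 °C to rt; then I2, THF, -78 °C; aq. potassium sodium tartrate, Na2S2O3
Reagents that add atoms: iodine, II
Why: Hydroxyl-directed trans-hydroalumination of the propargylic alcohol delivers hydride to C3 and holds aluminium on C4 in a five-membered oxaaluminacycle cis to C2, so iodinolysis with retention should give only the (Z)-iodide, the low temperature suppressing β-elimination of the C18 silyloxy group.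

Step 10
Reactants: 17 the (Z)-γ-hydroxy vinyl iodide of step 9
Product: 18 (2Z,4R,5R,8E,11Z,13S)-1,13-bis[(tert-butyldimethylsilyl)oxy]-2-iodo-8,12-dimethyl-5-(prop-1-en-2-yl)pentadeca-2,8,11,14-tetraen-4-yl acetate
Conditions: Ac2O, Et3N, DMAP (cat.), CH2Cl2, 0 °C to rt
Reagents that add atoms: acetic anhydride, CC(=O)OC(C)=O
Why: DMAP-catalysed acetylation installs the final C2 acetate and removes the only acidic proton before the borane step.

Step 11
Reactants: 18 the acyclic pentaene (Z)-vinyl iodide acetate of step 10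
Product: 20 (1R,2S,3E,7S,8Z,11E)-2-acetoxy-7,18-bis[(tert-butyldimethylsilyl)oxy]cembra-3,8,11,15-tetraene, via primary alkylborane 19 (not isolated)
Conditions: Sia2BH [bis(3-methylbutan-2-yl)borane, preformed THF solution, 1.3 equiv], THF, 0 °C to rt; H2O; then syringe-pump addition (final about 1 mM) to Pd(dppf)Cl2·CH2Cl2 (20 mol%), AsPh3 (40 mol%), Cs2CO3 (4 equiv), degassed DMF/THF/H2O, rt to 40 °C
Reagents that add atoms: none
Why: Disiamylborane adds anti-Markovnikov to C5=C6 to give the primary borane 19; zerovalent palladium then inserts into the C4–I bond with retention, the base-activated B–C5 bond transmetallates, and reductive elimination forms C4–C5. The closest known reaction type is the hydroboration/B-alkyl Suzuki–Miyaura macrocyclisation of ω-alkenyl vinyl iodides. The 14-membered carbocycle closes by C(sp2)–C(sp3) reductive elimination from a 15-membered palladacycle, the C3=C4 alkene staying endocyclic. No stereocentre is created; the C3=C4 geometry (C5 cis to C2) is controlled by the (Z)-iodide, and C1, C2 and C7 are spectators. The step needs chemoselective hydroboration, secured because C5=C6 is the only monosubstituted alkene and disiamylborane, unlike 9-BBN, clearly prefers it to the 1,1-disubstituted isopropenyl group next to branched C1, while only the primary alkyl group on boron is transferred. Ring closure must also outrun oligomerisation and 5-exo carbopalladation of the isopropenyl group, which slow addition at high dilution, mild temperature and the chelating dppf ligand should secure; C18 is carried as a silyl ether because a C18 acetate could be lost from the alkenylpalladium by β-elimination.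

Step 12
Reactants: 20 the bis-silylated macrocycle of step 11
Product: 21 (1R,2S,3E,7S,8Z,11E)-2-acetoxycembra-3,8,11,15-tetraene-7,18-diol
Conditions: HF·pyridine, pyridine, THF, 0 °C to rt
Reagents that add atoms: none
Why: Fluoride-driven cleavage of both silyl ethers under buffered conditions that leave the allylic C2 acetate and the alkenes untouched and cannot move the acetyl group, since O2 and O18 lie trans across C3=C4.

Step 13
Reactants: 21 (1R,2S,3E,7S,8Z,11E)-2-acetoxycembra-3,8,11,15-tetraene-7,18-diol
Product: 22 (1R,2S,3E,7S,8Z,11E)-2,18-diacetoxycembra-3,8,11,15-tetraen-7-ol (target)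
Conditions: AcCl (1.05 equiv), 2,4,6-collidine, CH2Cl2, -78 °C
Reagents that add atoms: acetyl chloride, CC(=O)Cl
Why: Kinetically controlled acylation with a hindered pyridine base at low temperature discriminates the unhindered primary allylic C18 hydroxyl from the secondary C7 hydroxyl flanked by the fully substituted C8.

Compound list
1 | geranyl acetate | CC(C)=CCC/C(C)=C/COC(C)=O | starting material
2 | (2E,6E)-8-hydroxy-3,7-dimethylocta-2,6-dien-1-yl acetate | OC/C(C)=C/CC/C(C)=C/COC(C)=O | intermediate
3 | racemic pent-1-en-4-yn-3-ol | C=CC(O)C#C | starting material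
4 | (Z)-[3-(bromomagnesiooxy)-2-methylpenta-1,4-dien-1-yl]magnesium bromide (chelate, not isolated) | Br[Mg]/C=C(/C)C(O[Mg]Br)C=C | intermediate
5 | racemic (Z)-2-methyl-1-(tributylstannyl)penta-1,4-dien-3-ol | CCCC[Sn](CCCC)(CCCC)/C=C(/C)C(O)C=C | intermediate
6 | racemic (2E,6E,9Z)-2,6,10-trimethyltrideca-2,6,9,12-tetraene-1,11-diol | OC/C(C)=C/CC/C(C)=C/C/C=C(/C)C(O)C=C | intermediate
7 | (2E,6E,9Z,11S)-11-hydroxy-2,6,10-trimethyltrideca-2,6,9,12-tetraen-1-yl acetate | CC(=O)OC/C(C)=C/CC/C(C)=C/C/C=C(/C)[C@@H](O)C=C | intermediate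
8 | (2E,6E,9Z,11S)-11-[(tert-butyldimethylsilyl)oxy]-2,6,10-trimethyltrideca-2,6,9,12-tetraen-1-yl acetate | CC(=O)OC/C(C)=C/CC/C(C)=C/C/C=C(/C)[C@@H](O[Si](C)(C)C(C)(C)C)C=C | intermediate
9 | (E)-allyl pinacol boronate of the C5–C17 chain | CC1(C)OB(C/C(C)=C/CC/C(C)=C/C/C=C(/C)[C@@H](O[Si](C)(C)C(C)(C)C)C=C)OC1(C)C | intermediate
10 | tert-butyldimethyl(prop-2-yn-1-yloxy)silane | C#CCO[Si](C)(C)C(C)(C)C | starting material
11 | lithium acetylide of 10 (not isolated) | [Li]C#CCO[Si](C)(C)C(C)(C)C | intermediate
12 | lithium 4-[(tert-butyldimethylsilyl)oxy]-1-(dimethylamino)but-2-yn-1-olate (not isolated) | CN(C)C(O[Li])C#CCO[Si](C)(C)C(C)(C)C | intermediate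
13 | 4-[(tert-butyldimethylsilyl)oxy]but-2-ynal | O=CC#CCO[Si](C)(C)C(C)(C)C | intermediate
14 | O-pinacolboryl ether of 15 (not isolated) | C=C(C)[C@@H](CC/C(C)=C/C/C=C(/C)[C@@H](O[Si](C)(C)C(C)(C)C)C=C)[C@H](C#CCO[Si](C)(C)C(C)(C)C)OB1OC(C)(C)C(C)(C)O1 | intermediate
15 | (4R,5R,8E,11Z,13S)-1,13-bis[(tert-butyldimethylsilyl)oxy]-8,12-dimethyl-5-(prop-1-en-2-yl)pentadeca-8,11,14-trien-2-yn-4-ol | C=C(C)[C@@H](CC/C(C)=C/C/C=C(/C)[C@@H](O[Si](C)(C)C(C)(C)C)C=C)[C@H](C#CCO[Si](C)(C)C(C)(C)C)O | intermediate
16 | sodium oxaaluminacyclopentene (alkenylalanate, Al on C4 and O2, not isolated) | C=C(C)[C@@H](CC/C(C)=C/C/C=C(/C)[C@@H](O[Si](C)(C)C(C)(C)C)C=C)[C@@H]1C=C(CO[Si](C)(C)C(C)(C)C)[Al-](OCCOC)(OCCOC)O1.[Na+] | intermediate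
17 | (2Z,4R,5R,8E,11Z,13S)-1,13-bis[(tert-butyldimethylsilyl)oxy]-2-iodo-8,12-dimethyl-5-(prop-1-en-2-yl)pentadeca-2,8,11,14-tetraen-4-ol | C=C(C)[C@@H](CC/C(C)=C/C/C=C(/C)[C@@H](O[Si](C)(C)C(C)(C)C)C=C)[C@H](/C=C(/CO[Si](C)(C)C(C)(C)C)I)O | intermediate
18 | acetate of 17 | C=C(C)[C@@H](CC/C(C)=C/C/C=C(/C)[C@@H](O[Si](C)(C)C(C)(C)C)C=C)[C@H](/C=C(/CO[Si](C)(C)C(C)(C)C)I)OC(C)=O | intermediate
19 | C5 bis(3-methylbutan-2-yl)borane derived from 18 (not isolated) | C=C(C)[C@@H](CC/C(C)=C/C/C=C(/C)[C@@H](O[Si](C)(C)C(C)(C)C)CCB(C(C)C(C)C)C(C)C(C)C)[C@H](/C=C(/CO[Si](C)(C)C(C)(C)C)I)OC(C)=O | intermediate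
20 | (1R,2S,3E,7S,8Z,11E)-2-acetoxy-7,18-bis[(tert-butyldimethylsilyl)oxy]cembra-3,8,11,15-tetraene | C=C(C)[C@H]1CC/C(C)=C/C/C=C(/C)[C@@H](O[Si](C)(C)C(C)(C)C)CC/C(CO[Si](C)(C)C(C)(C)C)=C\[C@@H]1OC(C)=O | intermediate
21 | (1R,2S,3E,7S,8Z,11E)-2-acetoxycembra-3,8,11,15-tetraene-7,18-diol | C=C(C)[C@H]1CC/C(C)=C/C/C=C(/C)[C@@H](O)CC/C(CO)=C\[C@@H]1OC(C)=O | intermediate
22 | (1R,2S,3E,7S,8Z,11E)-2,18-diacetoxycembra-3,8,11,15-tetraen-7-ol | C=C(C)[C@H]1CC/C(C)=C/C/C=C(/C)[C@@H](O)CC/C(COC(C)=O)=C\[C@@H]1OC(C)=O | target

Total step count: 13. Longest linear sequence: 11 steps (1, 3, 4, 5, 6, 8, 9, 10, 11, 12, 13, from geranyl acetate).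

Steps most likely to fail

Step 11. The isopropenyl group may be hydroborated in competition. The hindered borane may also transmetallate slowly, so that carbopalladation of the isopropenyl group or oligomerisation takes over. The fallback forms the same C4–C5 bond by an intramolecular Negishi coupling, which separates the chemoselectivity problem from the ring closure. It sets out from 18. Hydroboration with Sia2BH (again through 19) followed by oxidation with NaBO3·4H2O would give the primary C5 alcohol F1, which can be purified at this stage. An Appel reaction (I2, PPh3, imidazole) would give the primary C5 iodide F2. Zn dust with LiCl in THF should insert only into the C(sp3)–I bond to give the alkylzinc iodide F3. Slow addition of this to Pd2(dba)3/SPhos in THF at high dilution comes back to the route at 20.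

Step 8. Facial selectivity may be poor with the slim ynal, and any loss of (E)-geometry in the boronate would erode the anti selectivity. The fallback is a catalytic asymmetric Nozaki–Hiyama–Kishi allylation, which is stereoconvergent in the allyl geometry and also bypasses step 6. It sets out from 8. K2CO3 in MeOH would give the C16 allylic alcohol F4, and CBr4/PPh3 the C16 allylic bromide F5. CrCl2 (10 mol%), a chiral bis(oxazolinyl)carbazole ligand, Mn powder, Me3SiCl and i-Pr2NEt in THF with 13 would give the C2 trimethylsilyl ether F6. This forms through an (E)-configured allyl complex of trivalent chromium in a chair transition state (anti), the ligand controlling the face. Citric acid in MeOH removes the trimethylsilyl group and comes back to the route at 15.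

Step 9. The silyloxy group may be lost from the alkenylalanate by β-elimination to give an allene, or regiocontrol of the hydride delivery may be incomplete. The fallback places the iodine before the C1–C2 bond is made. It sets out from 13. Conjugate anti-hydroiodination (LiI, AcOH, MeCN, rt) would give (Z)-4-[(tert-butyldimethylsilyl)oxy]-3-iodobut-2-enal F7, with iodine cis to the formyl carbon. Allylboration of this enal with 9 under the conditions of step 8 would pass through the O-pinacolboryl ether of 17 F8 and, after aqueous work-up, come back to the route at 17.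

Further compounds
F1 | step 11 | primary C5 alcohol from 18 (vinyl converted to CH2CH2OH) | C=C(C)[C@@H](CC/C(C)=C/C/C=C(/C)[C@@H](O[Si](C)(C)C(C)(C)C)CCO)[C@H](/C=C(/CO[Si](C)(C)C(C)(C)C)I)OC(C)=O
F2 | step 11 | primary C5 iodide | C=C(C)[C@@H](CC/C(C)=C/C/C=C(/C)[C@@H](O[Si](C)(C)C(C)(C)C)CCI)[C@H](/C=C(/CO[Si](C)(C)C(C)(C)C)I)OC(C)=O
F3 | step 11 | C5 alkylzinc iodide | C=C(C)[C@@H](CC/C(C)=C/C/C=C(/C)[C@@H](O[Si](C)(C)C(C)(C)C)CC[Zn]I)[C@H](/C=C(/CO[Si](C)(C)C(C)(C)C)I)OC(C)=O
F4 | step 8 | (2E,6E,9Z,11S)-11-[(tert-butyldimethylsilyl)oxy]-2,6,10-trimethyltrideca-2,6,9,12-tetraen-1-ol | OC/C(C)=C/CC/C(C)=C/C/C=C(/C)[C@@H](O[Si](C)(C)C(C)(C)C)C=C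
F5 | step 8 | (2E,6E,9Z,11S)-1-bromo-11-[(tert-butyldimethylsilyl)oxy]-2,6,10-trimethyltrideca-2,6,9,12-tetraene | BrC/C(C)=C/CC/C(C)=C/C/C=C(/C)[C@@H](O[Si](C)(C)C(C)(C)C)C=C
F6 | step 8 | C2 trimethylsilyl ether of 15 | C=C(C)[C@@H](CC/C(C)=C/C/C=C(/C)[C@@H](O[Si](C)(C)C(C)(C)C)C=C)[C@H](C#CCO[Si](C)(C)C(C)(C)C)O[Si](C)(C)C
F7 | step 9 | (Z)-4-[(tert-butyldimethylsilyl)oxy]-3-iodobut-2-enal | O=C/C=C(/CO[Si](C)(C)C(C)(C)C)I
F8 | step 9 | O-pinacolboryl ether of 17 | C=C(C)[C@@H](CC/C(C)=C/C/C=C(/C)[C@@H](O[Si](C)(C)C(C)(C)C)C=C)[C@H](/C=C(/CO[Si](C)(C)C(C)(C)C)I)OB1OC(C)(C)C(C)(C)O1
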